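Numbering: pyrrolo[1,2-a]azepine core C1–C3, N4, C5–C9, C9a; C10–C12 are the spiro-lactone carbons (C11 carries CH3); C2'–C5' belong to the lactone on C3.
Retrosynthetic cuts, in order: C3'=C4' saturation; C3–C5'; N4–C5 (N,O-acetal, azepine ring); C6–C7 and the butenolide C–CH3; C9–C8 with the spiro-lactone C–O; C9–C10.
Enabling feature: C3 is alpha to N4 in the pyrrolidine ring and its partner C5' carries the lactone oxygen (N4–C3–C5'–O). That array is the retron of a 2-silyloxyfuran adding to an N4=C3 iminium ion, so C3 is carried as the lactam carbonyl of L-pyroglutamate (N4, C1–C3, C9a and C9 all come from L-glutamic acid) and becomes the iminium ion only in the coupling flask.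
Forward order: pyrrolidinone, then the C9 spiro-lactone, then the butenolide attached through C7, then the azepine closed at N4–C5, then tetracyclic lactam and silyloxyfuran joined at C3–C5', then hydrogenation.
Stereochemistry: C9a (L-glutamic acid) and C11 (methyl (S)-3-bromo-2-methylpropanoate) are bought; C9 (Felkin–Anh addition), C5 (thermodynamic), C3 and C5' (key step) and C3' (hydrogenation) are relayed by substrate control.

Key step: step 10

Assumption: the C5 N,O-acetal carbon is taken to epimerise by acid-reversible ring opening (N-acyliminium ion at the lactam stage, iminium carboxylate at the amine stage) and the configuration of the target is taken to be the favoured one; a C5 epimer formed in step 8 would be carried on and equilibrated after step 10.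

Step 1
Reactants: 1 L-glutamic acid; 2 4-methoxybenzaldehyde
Product: 5 (S)-1-(4-methoxybenzyl)-5-oxopyrrolidine-2-carboxylic acid, via imine 3 (not isolated), via N-PMB-glutamic acid 4 (not isolated)
Conditions: 2 M NaOH, H2O/MeOH, rt; NaBH4, 0 °C; HCl to pH 3; then H2O/EtOH, reflux
Reagents that add atoms: none
Why: Reductive amination of the amino acid followed by thermal lactamisation of the N-benzylated γ-amino acid is a standard entry to N-benzyl pyroglutamic acids and leaves the α-stereocentre, the future C9a, untouched.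

Step 2
Reactants: 5 (S)-1-(4-methoxybenzyl)-5-oxopyrrolidine-2-carboxylic acid; 6 methyl (S)-3-bromo-2-methylpropanoate
Product: 9 methyl (R)-4-[(S)-1-(4-methoxybenzyl)-5-oxopyrrolidin-2-yl]-2-methyl-4-oxobutanoate, via acid chloride 7 (not isolated), via organozinc bromide 8 (not isolated)
Conditions: 6, Zn dust, I2 (cat.), DMA, 70 °C; separately 5, (COCl)2, DMF (cat.), CH2Cl2, 0 °C to rt, evaporate; combine, Pd(PPh3)4 (5 mol %), THF, 0 °C to rt
Reagents that add atoms: none
Why: Palladium-catalysed acylation of a β-zincio ester (zinc homoenolate) with an acid chloride (Negishi acylation) should give the γ-keto ester under neutral conditions, so neither the α-amido centre (C9a) nor the ester α-centre (future C11, not at a reacting carbon) is epimerised.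

Step 3
Reactants: 9 methyl (R)-4-[(S)-1-(4-methoxybenzyl)-5-oxopyrrolidin-2-yl]-2-methyl-4-oxobutanoate
Product: 11 (3R,5R)-5-[(S)-1-(4-methoxybenzyl)-5-oxopyrrolidin-2-yl]-3-methyl-5-vinyldihydrofuran-2(3H)-one, via magnesium alkoxide 10 (not isolated)
Conditions: CH2=CHMgBr (1.5 equiv), LaCl3·2LiCl, THF, −78 to 0 °C; then 1 M HCl
Reagents that add atoms: vinylmagnesium bromide, C=C[Mg]Br
Why: Grignard 1,2-addition to the ketone and spontaneous γ-lactonisation of the tertiary alkoxide onto the methyl ester should give the lactone; the tertiary lactam cannot chelate (no nitrogen lone pair, lactam oxygen anti to C9a), so the polar Felkin–Anh arrangement with the C9a–N bond anti to the incoming vinyl group should set C9 as in the target, while the lanthanum salt suppresses enolisation.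

Step 4
Reactants: 11 (3R,5R)-5-[(S)-1-(4-methoxybenzyl)-5-oxopyrrolidin-2-yl]-3-methyl-5-vinyldihydrofuran-2(3H)-one
Product: 12 (3R,5R)-3-methyl-5-[(S)-5-oxopyrrolidin-2-yl]-5-vinyldihydrofuran-2(3H)-one
Conditions: CAN (3 equiv), MeCN/H2O 3:1, 0 °C to rt
Reagents that add atoms: none
Why: Oxidative cleavage of an N-(4-methoxybenzyl) lactam with ceric ammonium nitrate is standard and should leave the vinyl group and the lactone untouched.

Step 5
Reactants: 13 mucobromic acid
Product: 14 3,4-dibromo-5-methoxyfuran-2(5H)-one (racemic)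
Conditions: MeOH, H2SO4 (cat.), reflux
Reagents that add atoms: methanol, CO
Why: Acid-catalysed pseudo-ester formation (acetalisation of the lactol form of the pseudo-acid) is the standard protection of mucohalic acids.

Step 6
Reactants: 12 (3R,5R)-3-methyl-5-[(S)-5-oxopyrrolidin-2-yl]-5-vinyldihydrofuran-2(3H)-one; 14 3,4-dibromo-5-methoxyfuran-2(5H)-one
Product: 16 3-bromo-5-methoxy-4-{2-[(2S,4R)-4-methyl-5-oxo-2-[(S)-5-oxopyrrolidin-2-yl]tetrahydrofuran-2-yl]ethyl}furan-2(5H)-one (both epimers at the methoxy carbon), via alkylborane 15 (not isolated)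
Conditions: 9-BBN-H (2.2 equiv), THF, 0 °C to rt; then 14, PdCl2(dppf) (5 mol %), AsPh3, aq. K3PO4, DMF, rt
Reagents that add atoms: none
Why: Anti-Markovnikov hydroboration of the monosubstituted alkene with 9-BBN and B-alkyl Suzuki–Miyaura coupling, which in 3,4-dibromofuranones occurs first at the more electrophilic β-bromide (C4), should form the C6–C7 bond; the methoxy-bearing carbon is planarised in step 8, so its configuration is of no consequence.

Step 7
Reactants: 16 3-bromo-5-methoxy-4-{2-[(2S,4R)-4-methyl-5-oxo-2-[(S)-5-oxopyrrolidin-2-yl]tetrahydrofuran-2-yl]ethyl}furan-2(5H)-one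
Product: 17 5-methoxy-3-methyl-4-{2-[(2S,4R)-4-methyl-5-oxo-2-[(S)-5-oxopyrrolidin-2-yl]tetrahydrofuran-2-yl]ethyl}furan-2(5H)-one (both epimers at the methoxy carbon)
Conditions: Me4Sn, Pd2(dba)3 (cat.), P(o-tol)3, NMP, 80 °C
Reagents that add atoms: tetramethylstannane, C[Sn](C)(C)C
Why: Stille coupling of the remaining α-bromo enoate with tetramethyltin should install the butenolide methyl group under neutral conditions that spare the base-sensitive pseudo-ester.

Step 8
Reactants: 17 5-methoxy-3-methyl-4-{2-[(2S,4R)-4-methyl-5-oxo-2-[(S)-5-oxopyrrolidin-2-yl]tetrahydrofuran-2-yl]ethyl}furan-2(5H)-one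
Product: 18 tetracyclic lactam (5S,9S,9aS,11R): the target skeleton with C3 as lactam carbonyl, carrying the C9 spiro-lactone and the C5–C6-fused 3-methylbutenolide as N-acyl N,O-acetal
Conditions: CSA (20 mol %), toluene (0.01 M), 5 Å MS, 90 °C
Reagents that add atoms: none
Why: Acid-catalysed amidoalkylation, in which the pseudo-ester ionises to the acyloxocarbenium ion, the lactam N–H adds and methanol is removed, should close the seven-membered ring as the N-acyl N,O-acetal, and because the closure is reversible C5 is set under thermodynamic control.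

Step 9
Reactants: 19 3-methylfuran-2(5H)-one
Product: 20 3-methyl-2-(triisopropylsilyloxy)furan
Conditions: TIPSOTf, Et3N, CH2Cl2, 0 °C to rt
Reagents that add atoms: triisopropylsilyl trifluoromethanesulfonate, CC(C)[Si](C(C)C)(C(C)C)OS(=O)(=O)C(F)(F)F
Why: Soft enolisation of the butenolide with a silyl triflate and triethylamine should give the aromatic 2-silyloxyfuran.

Step 10
Reactants: 18 tetracyclic lactam; 20 3-methyl-2-(triisopropylsilyloxy)furan
Product: 23 C3 butenolide adduct (3S,5'S): the target with a C3'=C4' double bond in the lactone on C3, via silyl hemiaminal 21 (not isolated), via iminium salt 22 (not isolated)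
Conditions: IrCl(CO)(PPh3)2 (2 mol %), (Me2HSi)2O, toluene, rt; then 20 (2 equiv), 2-nitrobenzoic acid, MeCN, 0 °C to rt
Reagents that add atoms: none
Why: The iridium catalyst and the disiloxane should hydrosilylate only the lactam C3=O (an amide carbonyl is far more Lewis basic than the three lactone carbonyls) to the N,O-silyl hemiaminal 21, which the weak acid ionises to the N4=C3 iminium ion 22; the γ-carbon of silyloxyfuran 20 then adds in a vinylogous Mannich reaction and the silyl group is lost. The closest known reaction type is the iridium-catalysed reductive vinylogous Mannich addition of 2-silyloxyfurans to tertiary γ-lactams in the presence of lactones. No ring is closed; the furanone ring arrives intact. C3 is set by attack on the pyrrolinium face anti to the quaternary C9 substituent on C9a (2,5-trans, 3S), and C5' by the open transition state usual for silyloxyfuran additions to five-membered cyclic iminium ions, which gives the threo (3S,5'S) pair. The step needs site selectivity for C3 over the C5 N,O-acetal: ionisation at C3 expels an untethered silanolate irreversibly, ionisation at C5 gives a tethered carboxylate that recloses, and once N4=C3 exists the nitrogen lone pair can no longer open C5. The same reversible opening at the amine stage lets C5 settle in its thermodynamic configuration.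

Step 11
Reactants: 23 C3 butenolide adduct
Product: 24 target, CNP0155196.1
Conditions: H2 (1 atm), 5% Rh/C, EtOAc, rt
Reagents that add atoms: none
Why: Heterogeneous hydrogenation should reduce only the trisubstituted butenolide (the tetrasubstituted ring-fused butenolide is too hindered), adding hydrogen anti to the C5' substituent so that the methyl group ends cis to it (3'S).

Compound list
1 | L-glutamic acid | N[C@@H](CCC(=O)O)C(=O)O | starting material
2 | 4-methoxybenzaldehyde | COc1ccc(C=O)cc1 | starting material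
3 | (S)-2-[(E)-(4-methoxybenzylidene)amino]pentanedioic acid (present as disodium salt) | COc1ccc(/C=N/[C@@H](CCC(=O)O)C(=O)O)cc1 | intermediate (not isolated)
4 | (S)-2-[(4-methoxybenzyl)amino]pentanedioic acid | COc1ccc(CN[C@@H](CCC(=O)O)C(=O)O)cc1 | intermediate (not isolated)
5 | (S)-1-(4-methoxybenzyl)-5-oxopyrrolidine-2-carboxylic acid | O=C1CC[C@@H](C(=O)O)N1Cc1ccc(OC)cc1 | intermediate
6 | methyl (S)-3-bromo-2-methylpropanoate | COC(=O)[C@H](C)CBr | starting material
7 | (S)-1-(4-methoxybenzyl)-5-oxopyrrolidine-2-carbonyl chloride | O=C1CC[C@@H](C(=O)Cl)N1Cc1ccc(OC)cc1 | intermediate (not isolated)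
8 | [(S)-3-methoxy-2-methyl-3-oxopropyl]zinc bromide | COC(=O)[C@H](C)C[Zn]Br | intermediate (not isolated)
9 | methyl (R)-4-[(S)-1-(4-methoxybenzyl)-5-oxopyrrolidin-2-yl]-2-methyl-4-oxobutanoate | COC(=O)[C@H](C)CC(=O)[C@@H]1CCC(=O)N1Cc1ccc(OC)cc1 | intermediate
10 | bromomagnesium alkoxide of methyl (2R,4R)-4-hydroxy-4-[(S)-1-(4-methoxybenzyl)-5-oxopyrrolidin-2-yl]-2-methylhex-5-enoate | C=C[C@](O[Mg]Br)(C[C@@H](C)C(=O)OC)[C@@H]1CCC(=O)N1Cc1ccc(OC)cc1 | intermediate (not isolated)
11 | (3R,5R)-5-[(S)-1-(4-methoxybenzyl)-5-oxopyrrolidin-2-yl]-3-methyl-5-vinyldihydrofuran-2(3H)-one | C=C[C@]1(C[C@@H](C)C(=O)O1)[C@@H]1CCC(=O)N1Cc1ccc(OC)cc1 | intermediate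
12 | (3R,5R)-3-methyl-5-[(S)-5-oxopyrrolidin-2-yl]-5-vinyldihydrofuran-2(3H)-one | C=C[C@]1(C[C@@H](C)C(=O)O1)[C@@H]1CCC(=O)N1 | intermediate
13 | mucobromic acid, 3,4-dibromo-5-hydroxyfuran-2(5H)-one | OC1OC(=O)C(Br)=C1Br | starting material
14 | 3,4-dibromo-5-methoxyfuran-2(5H)-one (racemic) | COC1OC(=O)C(Br)=C1Br | intermediate
15 | 9-{2-[(2S,4R)-4-methyl-5-oxo-2-[(S)-5-oxopyrrolidin-2-yl]tetrahydrofuran-2-yl]ethyl}-9-borabicyclo[3.3.1]nonane | C(C[C@]1(C[C@@H](C)C(=O)O1)[C@@H]1CCC(=O)N1)B1C2CCCC1CCC2 | intermediate (not isolated)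
16 | 3-bromo-5-methoxy-4-{2-[(2S,4R)-4-methyl-5-oxo-2-[(S)-5-oxopyrrolidin-2-yl]tetrahydrofuran-2-yl]ethyl}furan-2(5H)-one (both epimers at the methoxy carbon) | COC1OC(=O)C(Br)=C1CC[C@]1(C[C@@H](C)C(=O)O1)[C@@H]1CCC(=O)N1 | intermediate
17 | 5-methoxy-3-methyl-4-{2-[(2S,4R)-4-methyl-5-oxo-2-[(S)-5-oxopyrrolidin-2-yl]tetrahydrofuran-2-yl]ethyl}furan-2(5H)-one (both epimers at the methoxy carbon) | COC1OC(=O)C(C)=C1CC[C@]1(C[C@@H](C)C(=O)O1)[C@@H]1CCC(=O)N1 | intermediate
18 | tetracyclic lactam (5S,9S,9aS,11R): target skeleton with C3=O and no C3 substituent | CC1=C2CC[C@]3(C[C@@H](C)C(=O)O3)[C@@H]3CCC(=O)N3[C@H]2OC1=O | intermediate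
19 | 3-methylfuran-2(5H)-one | CC1=CCOC1=O | starting material
20 | 3-methyl-2-(triisopropylsilyloxy)furan | CC1=C(O[Si](C(C)C)(C(C)C)C(C)C)OC=C1 | intermediate
21 | C3 O-(1,1,3,3-tetramethyldisiloxanyl) hemiaminal of 18 (either C3 epimer) | CC1=C2CC[C@]3(C[C@@H](C)C(=O)O3)[C@@H]3CCC(O[Si](C)(C)O[SiH](C)C)N3[C@H]2OC1=O | intermediate (not isolated)
22 | N4=C3 iminium 2-nitrobenzoate of the tetracycle | CC1=C2CC[C@]3(C[C@@H](C)C(=O)O3)[C@@H]3CCC=[N+]3[C@H]2OC1=O.[O-]C(=O)c1ccccc1[N+](=O)[O-] | intermediate (not isolated)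
23 | C3 butenolide adduct (3S,5'S,5S,9S,9aS,11R): target with C3'=C4' double bond | CC1=C2CC[C@]3(C[C@@H](C)C(=O)O3)[C@@H]3CC[C@@H]([C@@H]4C=C(C)C(=O)O4)N3[C@H]2OC1=O | intermediate
24 | CNP0155196.1 (3S,3'S,5'S,5S,9S,9aS,11R) | CC1=C2CC[C@]3(C[C@@H](C)C(=O)O3)[C@@H]3CC[C@@H]([C@@H]4C[C@H](C)C(=O)O4)N3[C@H]2OC1=O | target

Total step count: 11. Longest linear sequence: 9 steps (1, 2, 3, 4, 6, 7, 8, 10, 11).

Steps most likely to fail

Step 10. The hydrosilylation of the electron-poor N-acyl N,O-acetal lactam may be sluggish, ionisation at C5 may compete with ionisation at C3, or face selectivity at the iminium ion may erode. The fallback forms the C3–C5' bond before the azepine is closed. It sets out from 17: Cp2Zr(H)Cl (THF, rt) should reduce the secondary lactam to the cyclic imine F1. Silyl triflate-catalysed vinylogous Mannich addition of 20 (TIPSOTf cat., CH2Cl2, −78 °C, then aq. NaHCO3), anti to the C9 substituent, should give the 2,5-trans secondary amine F2. Warming F2 with acetic acid in toluene lets the amine displace methanol from the pseudo-ester and close the N,O-acetal, which returns the route at 23.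

Step 3. Facial selectivity in the open Felkin–Anh transition state may be low, or enolisation of the ketone may compete. The fallback reverses the order in which the two carbon groups reach C9 and uses a rigid chelate instead. It sets out from 1: thermal cyclodehydration (H2O, 140 °C) gives L-pyroglutamic acid F3. EDC and N,O-dimethylhydroxylamine give the N-methoxy-N-methylamide F4. Lithium (trimethylsilyl)acetylide (2.2 equiv, THF, −78 °C) gives the ynone F5. The Grignard reagent from the TBS ether of (S)-3-bromo-2-methylpropan-1-ol (3 equiv, THF, −78 °C) should add to the five-membered N-magnesio lactam–ketone chelate from the face of the C9a hydrogen to give the tertiary propargylic alcohol F6. TBAF removes both silyl groups to give the alkynyl diol F7. TEMPO/PhI(OAc)2 oxidises the primary alcohol and closes the lactol to the ethynyl lactone F8. Semihydrogenation (H2, Pd/CaCO3/Pb, quinoline) returns the route at 12.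

Step 8. The weakly nucleophilic lactam nitrogen may not close the seven-membered ring, leaving an unfavourable equilibrium or oligomers. The fallback forms N4–C5 intermolecularly and closes the azepine through the C6–C7 bond. It sets out from 12 and 13: acid-catalysed condensation (TsOH, toluene, reflux, water removal) gives the N-(dibromofuranonyl) lactam F9. 9-BBN-H hydroborates the vinyl group to the alkylborane F10. Intramolecular B-alkyl Suzuki–Miyaura coupling at the β-bromide (PdCl2(dppf), AsPh3, aq. K3PO4, DMF, high dilution) gives the bromo tetracycle F11. Stille coupling with Me4Sn, followed by brief CSA treatment to equilibrate C5, returns the route at 18.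

Further compounds
F1 | step 10 | cyclic imine, 4-{2-[(2S,4R)-2-[(S)-3,4-dihydro-2H-pyrrol-2-yl]-4-methyl-5-oxotetrahydrofuran-2-yl]ethyl}-5-methoxy-3-methylfuran-2(5H)-one | COC1OC(=O)C(C)=C1CC[C@]1(C[C@@H](C)C(=O)O1)[C@@H]1CCC=N1
F2 | step 10 | secondary amine, 2,5-trans pyrrolidine carrying the (S)-4-methyl-5-oxo-2,5-dihydrofuran-2-yl group at C3 and the pseudo-ester side chain | COC1OC(=O)C(C)=C1CC[C@]1(C[C@@H](C)C(=O)O1)[C@@H]1CC[C@@H]([C@@H]2C=C(C)C(=O)O2)N1
F3 | step 3 | L-pyroglutamic acid | O=C1CC[C@@H](C(=O)O)N1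
F4 | step 3 | (S)-N-methoxy-N-methyl-5-oxopyrrolidine-2-carboxamide | CON(C)C(=O)[C@@H]1CCC(=O)N1
F5 | step 3 | (S)-5-[3-(trimethylsilyl)propioloyl]pyrrolidin-2-one | C[Si](C)(C)C#CC(=O)[C@@H]1CCC(=O)N1
F6 | step 3 | (S)-5-[(3R,5R)-6-(tert-butyldimethylsilyloxy)-3-hydroxy-5-methyl-1-(trimethylsilyl)hex-1-yn-3-yl]pyrrolidin-2-one | C[Si](C)(C)C#C[C@](O)(C[C@@H](C)CO[Si](C)(C)C(C)(C)C)[C@@H]1CCC(=O)N1
F7 | step 3 | (S)-5-[(3R,5R)-3,6-dihydroxy-5-methylhex-1-yn-3-yl]pyrrolidin-2-one | C#C[C@](O)(C[C@@H](C)CO)[C@@H]1CCC(=O)N1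
F8 | step 3 | (3R,5R)-5-ethynyl-3-methyl-5-[(S)-5-oxopyrrolidin-2-yl]dihydrofuran-2(3H)-one | C#C[C@]1(C[C@@H](C)C(=O)O1)[C@@H]1CCC(=O)N1
F9 | step 8 | (3R,5R)-5-[(S)-1-(3,4-dibromo-5-oxo-2,5-dihydrofuran-2-yl)-5-oxopyrrolidin-2-yl]-3-methyl-5-vinyldihydrofuran-2(3H)-one (both C5 epimers) | C=C[C@]1(C[C@@H](C)C(=O)O1)[C@@H]1CCC(=O)N1C1OC(=O)C(Br)=C1Br
F10 | step 8 | B-alkyl-9-BBN adduct of F9 | C(C[C@]1(C[C@@H](C)C(=O)O1)[C@@H]1CCC(=O)N1C1OC(=O)C(Br)=C1Br)B1C2CCCC1CCC2
F11 | step 8 | bromo tetracycle, 18 with Br in place of the butenolide methyl group | BrC1=C2CC[C@]3(C[C@@H](C)C(=O)O3)[C@@H]3CCC(=O)N3C2OC1=O
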